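**Strategy.** The target is a 1,4-benzoquinone (six-membered ring: C1 and C4 carbonyl, C2 hydroxyl, C5 methoxy, C6 H) whose C3 carries an unbranched docosyl chain C1'–C22'. Everything rests on cutting that chain between C2' and C3'. The ring is carried as an oxidisable 1,2,4,5-tetramethoxybenzene whose C3, crowded by the C2 and C4 methoxy groups, bears only a slim ethynyl group (C1'≡C2'). Deprotonated, this alkyne attacks 1-bromoicosane in an SN2 reaction, which completes the whole carbon skeleton in one operation at a site clear of the ring's ortho substituents. Hydrogenation, oxidation with (NH4)2Ce(NO3)6 and selective hydrolysis of the C2 methoxy group then finish the target.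

Key step: step 3

Remark: the target has no stereocenter and no stereogenic double bond, so no stereochemical control is required; the chain is taken as unbranched n-docosyl (22 carbons).

**Step 1**
Reactants: 1 1,2,4,5-tetramethoxybenzene
Product: 4 2,3,5,6-tetramethoxybenzaldehyde, via aryllithium 2 (not isolated), via lithium hemiaminal alkoxide 3 (not isolated)
Conditions: n-BuLi (1.05 equiv), TMEDA, THF, 0 °C → rt; DMF, −78 °C → rt; 1 M HCl
Reagents that add atoms: N,N-dimethylformamide, CN(C)C=O
Why: Directed ortho-metalation removes the ring proton that lies between two methoxy groups, and the aryllithium adds once to DMF (Bouveault-type formylation) to give a tetrahedral lithium alkoxide that cannot over-add and collapses to the aldehyde on acidic work-up.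

**Step 2**
Reactants: 4 2,3,5,6-tetramethoxybenzaldehyde; 5 dimethyl (1-diazo-2-oxopropyl)phosphonate
Product: 7 3-ethynyl-1,2,4,5-tetramethoxybenzene, via diazoalkene 6 (not isolated)
Conditions: K2CO3, MeOH/THF, 0 °C → rt
Reagents that add atoms: none
Why: Seyferth–Gilbert homologation in its Ohira–Bestmann form: methanolysis of 5 releases the dimethyl (diazomethyl)phosphonate anion, which olefinates the non-enolisable aldehyde in Horner–Wadsworth–Emmons fashion to diazoalkene 6, and loss of N2 with 1,2-shift should give the terminal alkyne under conditions that leave aryl methyl ethers alone.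

**Step 3**
Reactants: 7 3-ethynyl-1,2,4,5-tetramethoxybenzene; 8 1-bromoicosane
Product: 10 3-(docos-1-yn-1-yl)-1,2,4,5-tetramethoxybenzene, via lithium acetylide 9 (not isolated)
Conditions: n-BuLi (1.05 equiv), THF, −78 → 0 °C; then 8 (1.2 equiv, warm THF solution), DMPU, 0 → 40 °C
Reagents that add atoms: none
Why: n-BuLi removes the acetylenic proton of 7, which is many orders of magnitude more acidic than the ring C6–H, and the resulting lithium acetylide 9 attacks the CH2–Br carbon of 8 from the backside in an SN2 displacement once DMPU has loosened the acetylide aggregates, forming the C2'–C3' bond. The closest known reaction type is the alkylation of lithium arylacetylides with primary alkyl bromides in THF containing a dipolar aprotic cosolvent. No ring is closed, so no mode of closure applies, and no stereocenter or stereogenic double bond is formed, so no control element is needed. The selectivity required is substitution over dehydrobromination of 8 and reaction at the acetylide carbon only; the electrophile is primary and unbranched, the acetylide is a weak base of minimal steric demand, and its nucleophilic carbon C2' lies two collinear atoms outside the pocket between the C2 and C4 methoxy groups, so the crowding at C3 never enters the transition state. Limiting the base to one equivalent should leave C6–H and the methoxy groups untouched.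

**Step 4**
Reactants: 10 3-(docos-1-yn-1-yl)-1,2,4,5-tetramethoxybenzene
Product: 11 3-docosyl-1,2,4,5-tetramethoxybenzene
Conditions: H2 (1 atm), 10% Pd/C, EtOAc/EtOH, rt
Reagents that add atoms: none
Why: Heterogeneous catalytic hydrogenation should saturate the disubstituted alkyne through the alkene to the alkane, while the arene and its methyl ethers are inert and no alkene geometry or stereocenter is at stake.

**Step 5**
Reactants: 11 3-docosyl-1,2,4,5-tetramethoxybenzene
Product: 12 3-docosyl-2,5-dimethoxycyclohexa-2,5-diene-1,4-dione
Conditions: (NH4)2Ce(NO3)6 (2.5 equiv), MeCN/CH2Cl2/H2O, 0 °C → rt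
Reagents that add atoms: water, O
Why: Oxidative demethylation of a para-dimethoxyarene by tetravalent cerium proceeds by two one-electron oxidations with attack of water at the ipso carbons and loss of two molecules of methanol, and because both para-related methoxy pairs of 11 lead to the same 2,5-dimethoxy-1,4-benzoquinone, regiochemistry is not an issue.

**Step 6**
Reactants: 12 3-docosyl-2,5-dimethoxycyclohexa-2,5-diene-1,4-dione
Product: 13 3-docosyl-2-hydroxy-5-methoxycyclohexa-2,5-diene-1,4-dione
Conditions: 70% aq HClO4, 1,4-dioxane/CH2Cl2, rt
Reagents that add atoms: water, O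
Why: Acid-catalysed hydrolysis of a vinylogous methyl ester by addition of water and elimination of methanol is known to occur preferentially at the methoxy group next to the alkyl chain in 3-alkyl-2,5-dimethoxy-1,4-benzoquinones (the C2 methoxy, wedged between the C3 chain and the C1 carbonyl), while the unhindered, fully conjugated C5 methoxy group should survive.

**Compound list**
1 | 1,2,4,5-tetramethoxybenzene | COc1cc(OC)c(OC)cc1OC | starting material
2 | (2,3,5,6-tetramethoxyphenyl)lithium | [Li]c1c(OC)c(OC)cc(OC)c1OC | intermediate (not isolated)
3 | lithium (dimethylamino)(2,3,5,6-tetramethoxyphenyl)methanolate, racemic | [Li+].[O-]C(N(C)C)c1c(OC)c(OC)cc(OC)c1OC | intermediate (not isolated)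
4 | 2,3,5,6-tetramethoxybenzaldehyde | O=Cc1c(OC)c(OC)cc(OC)c1OC | intermediate
5 | dimethyl (1-diazo-2-oxopropyl)phosphonate | COP(=O)(OC)C(=[N+]=[N-])C(C)=O | starting material
6 | 3-(2-diazoethenyl)-1,2,4,5-tetramethoxybenzene | [N-]=[N+]=C=Cc1c(OC)c(OC)cc(OC)c1OC | intermediate (not isolated)
7 | 3-ethynyl-1,2,4,5-tetramethoxybenzene | C#Cc1c(OC)c(OC)cc(OC)c1OC | intermediate
8 | 1-bromoicosane | CCCCCCCCCCCCCCCCCCCCBr | starting material
9 | lithium (2,3,5,6-tetramethoxyphenyl)ethynide | [Li]C#Cc1c(OC)c(OC)cc(OC)c1OC | intermediate (not isolated)
10 | 3-(docos-1-yn-1-yl)-1,2,4,5-tetramethoxybenzene | CCCCCCCCCCCCCCCCCCCCC#Cc1c(OC)c(OC)cc(OC)c1OC | intermediate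
11 | 3-docosyl-1,2,4,5-tetramethoxybenzene | CCCCCCCCCCCCCCCCCCCCCCc1c(OC)c(OC)cc(OC)c1OC | intermediate
12 | 3-docosyl-2,5-dimethoxycyclohexa-2,5-diene-1,4-dione | CCCCCCCCCCCCCCCCCCCCCCC1=C(OC)C(=O)C=C(OC)C1=O | intermediate
13 | 3-docosyl-2-hydroxy-5-methoxycyclohexa-2,5-diene-1,4-dione (CNP0107063.0) | CCCCCCCCCCCCCCCCCCCCCCC1=C(O)C(=O)C=C(OC)C1=O | target

**Totals**
Total steps: 6. Longest linear sequence: 6 steps (1 → 4 → 7 → 10 → 11 → 12 → 13); 5 and 8 are purchased.

**Steps most likely to fail**

Step 3 (key step). The substitution may stall because the waxy bromide dissolves poorly at the temperatures where the acetylide is best behaved, or because the aggregated acetylide reacts too slowly and dehydrobromination of the bromide catches up. The fallback attaches the chain in one piece at the ring carbon with a more reactive nucleophile. It sets out from 1: aryllithium 2 is generated as in step 1 and alkylated with purchased 1-bromodocosane (CCCCCCCCCCCCCCCCCCCCCCBr) in THF/DMPU at 0 °C → rt. This alkylation of a doubly ortho-methoxylated aryllithium with a primary bromide is a known reaction type; it forms the C3–C1' bond and comes back to the route at 11. No compound outside the compound list would be made (F0).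

Step 6. The hydrolysis may fail to discriminate between the two vinylogous esters, cleaving both, or may stop short because the long-chain quinone stays out of solution. The fallback moves the selectivity to an etherification. It sets out from 12, which is hydrolysed exhaustively (2 M NaOH, EtOH/THF, reflux, then HCl) to 3-docosyl-2,5-dihydroxycyclohexa-2,5-diene-1,4-dione F1. Acid-catalysed mono-etherification of F1 (MeOH, cat. H2SO4, reflux, stopped at the mono-ether) is a vinylogous Fischer esterification in which the hydroxyl next to C6–H, not shielded by the chain, should react first. It comes back to the route at 13.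

Step 2. Olefination of the doubly ortho-substituted, electron-rich aldehyde may be so slow that the diazophosphonate anion decomposes before conversion is complete. The fallback is the Corey–Fuchs sequence. It sets out from 4, which with CBr4/PPh3 (CH2Cl2, 0 °C) should give 3-(2,2-dibromoethenyl)-1,2,4,5-tetramethoxybenzene F2. Treatment of F2 with n-BuLi (2.1 equiv, THF, −78 °C → rt) brings about bromine–lithium exchange, elimination and 1,2-shift to lithium acetylide 9, which is protonated on aqueous work-up. It comes back to the route at 7.

**Further compounds**
F0 | step 3 | none | none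
F1 | step 6 | 3-docosyl-2,5-dihydroxycyclohexa-2,5-diene-1,4-dione | CCCCCCCCCCCCCCCCCCCCCCC1=C(O)C(=O)C=C(O)C1=O
F2 | step 2 | 3-(2,2-dibromoethenyl)-1,2,4,5-tetramethoxybenzene | BrC(Br)=Cc1c(OC)c(OC)cc(OC)c1OC
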